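All constants come from no measurement; no experiment stands behind them.

We have to decide which of the given numbers must be known well before this flask is run.

substrate 0.63 M; gas phase 22 mM (held); time 5.0 d

    gas phase ⇌ dissolved gas, rate k1*(csat - [dissolved gas]) (k1 = 8.9 /h, csat = 22 mM)
    substrate + dissolved gas → target (k2 = 110 /M/h)
    crystals ⇌ target, rate k3*(cs3 - [target]) while solid is left; crystals form when [target] > cs3 (cs3 = 0.057 M, k3 = 6.4 /h)
    target ⇌ isomer of the product (K4 = 23, k4 = 0.018 /h)

- for target the crystals are counted in
- as a solid, counted per litre of solution: crystals
- at the start none of the gas is dissolved
- run time (flask): 5.0 d

- target and crystals together at 5.0 d, in percent of the substrate charged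
- the change that raises the amount of target and crystals together at 5.0 d, in percent of the substrate charged most ("none" if none brings more than 2 percentage points) (north / north-east / south-east / south-west / none)
- amount of target and crystals together at 5.0 d, in percent of the substrate charged, after south-west

We take the numbers in turn. Gas transfer delivers at most 0.196 M/h, so the charge needs at least 3.22 h, and the tail of the substrate decays with a time constant of 0.413 h. Errors in the transfer coefficient, the saturation concentration or the rate constant of step two therefore shift a stage that is short against the run.

The dissolution coefficient matters little because dissolution is much faster than isomerisation: while crystals stand, we reckon dissolved target at 0.281% below the solubility. The equilibrium constant counts more than that, since we reckon the back rate at 9.39% of the forward rate at the end.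

The numbers to know well are therefore the solubility, the isomerisation rate constant, the time and the charge. While crystals stand, dissolved target stays near the solubility because dissolution is faster than isomerisation, so we take isomer to form pseudo-zero-order. We call the forward rate at the solubility the crystal-fed isomer rate:

r = 0.018 /h × 0.057 M = 1.03 mM/h

isomer at the end = r × 5.0 d = 0.123 M

The crystal stock, the charge less the solubility, is 0.573 M, and at r we reckon that it lasts 23.3 d, longer than the run. Our reckoning gives y = 80.5%, and the same after south-west, 80.5%. Doubling the solubility doubles r, so our choice is none.

The forecast gives 81.4%, none and 81.4%, holding that “isomer forms at a nearly constant, slightly slowing rate”. Its y stands above ours.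

The simulation gives 81.2%, none and 81.2%. Doubling the solubility changes y by −19 percentage points, and doubling the dissolution coefficient by 0.091 points.

In this flask r × time is 19.5% of the charge, and at 5.00 d the isomer stands at 18.8% with crystals at 72.2%. The forecast's ground goes when crystals do not last the run. The neighbour charged with 0.16 M of substrate has a crystal stock of 0.103 M, less than the 0.123 M that r asks for, so at r we reckon that it lasts 4.17 d, short of the run. In that neighbour at 5.00 d, crystals stand at 0%, isomer at 72.2% and y at 27.8%.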